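**Retrosynthetic overview**

1. The C8 angelate is attached last to a hydroxy acetate; the C6 acetate is installed earlier, while the C8 oxygen is still locked in an oxygen bridge.
2. The cycloheptene with the tetrasubstituted C1=C10 alkene comes from an oxygen-bridged tricycle by reductive opening of the C1–O bond (hydride to C9, C8–OH released).
3. Key step: an intramolecular (4+3) cycloaddition of a 2-silyloxyallyl cation (C5–C6–C7, both α-carbons of the C6 ketone electrophilic) onto a tethered 3-methylfuran. It forms C5–C1 and then C7–C8, so the five-membered and the seven-membered ring close in this one step.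
4. The cation precursor is the enol silane of an α,β-epoxy ketone, made by Sharpless epoxidation of an E-allylic alcohol (sets C4; C5 is inverted in the key step) and addition of isobutylmagnesium bromide.
5. The allylic alcohol comes from 3-methylfuran, methyl vinyl ketone and triethyl phosphonoacetate.

Assumption: atom labels C1–C15 follow guaiane numbering of the target (C4 carbinol, C5 ring-fusion CH, C6 acetoxy carbon, C7 isopropyl carbon, C8 angeloyloxy carbon, C1=C10 ring alkene); 3-methylfuran and angelic acid are taken as purchasable.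

**Route**

Step 1
Reactants: 1 3-methylfuran; 2 but-3-en-2-one (methyl vinyl ketone)
Product: 3 4-(3-methylfuran-2-yl)butan-2-one
Conditions: In(OTf)3 (2 mol %), MeCN, 0 °C → rt (1.5 equiv of 1)
Reagents that add atoms: none
Why: Friedel–Crafts-type conjugate addition of the furan to the enone, which goes to the furan 2-position because that α-carbon is activated by both the ring oxygen and the adjacent methyl group; no stereocenter is formed.

Step 2
Reactants: 3 4-(3-methylfuran-2-yl)butan-2-one; 4 triethyl phosphonoacetate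
Product: 5 ethyl (2E)-3-methyl-5-(3-methylfuran-2-yl)pent-2-enoate
Conditions: NaH, THF, 0 °C → rt; minor Z isomer removed by chromatography
Reagents that add atoms: none
Why: Horner–Wadsworth–Emmons olefination of a methyl ketone gives mainly the E trisubstituted enoate, and pure E material is needed because the alkene geometry later becomes the C4/C5 relative configuration.

Step 3
Reactants: 5 ethyl (2E)-3-methyl-5-(3-methylfuran-2-yl)pent-2-enoate
Product: 6 (2E)-3-methyl-5-(3-methylfuran-2-yl)pent-2-en-1-ol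
Conditions: i-Bu2AlH (2.2 equiv), CH2Cl2, −78 °C; aq. potassium sodium tartrate
Reagents that add atoms: none
Why: 1,2-reduction of the conjugated ester by the aluminium hydride gives the allylic alcohol with the alkene geometry unchanged.

Step 4
Reactants: 6 (2E)-3-methyl-5-(3-methylfuran-2-yl)pent-2-en-1-ol
Product: 7 [(2S,3S)-3-methyl-3-[2-(3-methylfuran-2-yl)ethyl]oxiran-2-yl]methanol
Conditions: Ti(OiPr)4 (5 mol %), L-(+)-diethyl tartrate (6 mol %), t-BuOOH, 4 Å MS, CH2Cl2, −20 °C
Reagents that add atoms: tert-butyl hydroperoxide CC(C)(C)OO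
Why: Sharpless asymmetric epoxidation, which with L-(+)-tartrate gives the (2S,3S)-epoxide of an E-3,3-disubstituted allylic alcohol (the geraniol case); this sets C4 as S and sets the C5 centre that is inverted in the key step.

Step 5
Reactants: 7 [(2S,3S)-3-methyl-3-[2-(3-methylfuran-2-yl)ethyl]oxiran-2-yl]methanol
Product: 8 (2R,3S)-3-methyl-3-[2-(3-methylfuran-2-yl)ethyl]oxirane-2-carbaldehyde
Conditions: Dess–Martin periodinane, pyridine, CH2Cl2, 0 °C → rt
Reagents that add atoms: none
Why: Dess–Martin oxidation of the primary alcohol under buffered, non-acidic conditions that leave the epoxide, its configuration and the furan untouched.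

Step 6
Reactants: 8 (2R,3S)-3-methyl-3-[2-(3-methylfuran-2-yl)ethyl]oxirane-2-carbaldehyde; 9 isobutylmagnesium bromide
Product: 10 3-methyl-1-[(2S,3S)-3-methyl-3-[2-(3-methylfuran-2-yl)ethyl]oxiran-2-yl]butan-1-ol (both carbinol epimers)
Conditions: THF, −78 °C; aq. NH4Cl
Reagents that add atoms: none
Why: Grignard addition to the aldehyde is much faster than epoxide opening at −78 °C, and the new carbinol centre need not be controlled because it is oxidised in the next step.

Step 7
Reactants: 10 3-methyl-1-[(2S,3S)-3-methyl-3-[2-(3-methylfuran-2-yl)ethyl]oxiran-2-yl]butan-1-ol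
Product: 11 3-methyl-1-[(2R,3S)-3-methyl-3-[2-(3-methylfuran-2-yl)ethyl]oxiran-2-yl]butan-1-one
Conditions: Dess–Martin periodinane, pyridine, CH2Cl2, 0 °C → rt
Reagents that add atoms: none
Why: Dess–Martin oxidation of the secondary alcohol gives the α,β-epoxy ketone without epimerising the epoxide carbon.

Step 8
Reactants: 11 3-methyl-1-[(2R,3S)-3-methyl-3-[2-(3-methylfuran-2-yl)ethyl]oxiran-2-yl]butan-1-one
Product: 12 triethyl({(1Z)-3-methyl-1-[(2R,3S)-3-methyl-3-[2-(3-methylfuran-2-yl)ethyl]oxiran-2-yl]but-1-en-1-yl}oxy)silane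
Conditions: TESOTf (1.2 equiv), Et3N (2.0 equiv), CH2Cl2, −78 → 0 °C; filtration through Et3N-deactivated silica
Reagents that add atoms: triethylsilyl trifluoromethanesulfonate CC[Si](CC)(CC)OS(=O)(=O)C(F)(F)F
Why: Soft enolisation and O-silylation toward the only enolisable side (C7) gives the Z enol silane (isopropyl cis to the silyloxy group, away from the epoxide carbon), and the excess amine keeps the medium free of Lewis acid so the epoxide survives.

Step 9
Reactants: 12 triethyl({(1Z)-3-methyl-1-[(2R,3S)-3-methyl-3-[2-(3-methylfuran-2-yl)ethyl]oxiran-2-yl]but-1-en-1-yl}oxy)silane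
Product: 14 (1S,4S,5S,7R,8S)-4,10-dimethyl-7-(propan-2-yl)-4-[(triethylsilyl)oxy]-11-oxatricyclo[6.2.1.0(1,5)]undec-9-en-6-one, via C7-epimeric cycloadduct 13 (not isolated)
Conditions: TESOTf (20 mol %), CH2Cl2 (0.01 M), −78 °C; then DBU (0.3 equiv), 0 °C → rt
Reagents that add atoms: none
Why: Intramolecular (4+3) cycloaddition of an epoxy enol silane, in which the silyl triflate opens the epoxide at C5 to a 2-silyloxyallyl cation so that both α-carbons of the C6 ketone act as electrophiles; the tethered furan carbon C1 attacks C5 anti to the leaving oxygen (inversion at C5, C4 untouched, hence the C4 oxygen cis to H5), the enol silane terminus C7 then closes onto furan carbon C8 and silicon ends on the C4 oxygen, the short tether and the clash between the C4 methyl and the furan methyl in the alternative arrangement placing H5 anti to the oxygen bridge, and DBU finally converts any epimer with an axial C7 isopropyl group (13) into the equatorial epimer 14.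

Step 10
Reactants: 14 (1S,4S,5S,7R,8S)-4,10-dimethyl-7-(propan-2-yl)-4-[(triethylsilyl)oxy]-11-oxatricyclo[6.2.1.0(1,5)]undec-9-en-6-one
Product: 16 (1S,4S,5S,6R,7R,8S)-4,10-dimethyl-7-(propan-2-yl)-4-[(triethylsilyl)oxy]-11-oxatricyclo[6.2.1.0(1,5)]undec-9-en-6-yl acetate, via lithium alkoxide 15 (not isolated)
Conditions: LiBH(s-Bu)3 (1.3 equiv), THF, −78 °C; then Ac2O (5 equiv), DMAP (0.2 equiv), −78 °C → rt
Reagents that add atoms: acetic anhydride CC(=O)OC(C)=O
Why: Substrate-controlled ketone reduction with in situ acetylation, in which the bulky hydride reaches C6 from the face of the oxygen bridge because the other face is covered by the C9=C10 bridge, giving the C6 oxygen anti to the bridge and cis to the isopropyl group (6R); the alkoxide is acetylated while the C8 oxygen is still tied up in the bridge.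

Step 11
Reactants: 16 (1S,4S,5S,6R,7R,8S)-4,10-dimethyl-7-(propan-2-yl)-4-[(triethylsilyl)oxy]-11-oxatricyclo[6.2.1.0(1,5)]undec-9-en-6-yl acetate
Product: 18 (3S,3aR,4R,5R,6S)-3,6-dihydroxy-3,8-dimethyl-5-(propan-2-yl)-1,2,3,3a,4,5,6,7-octahydroazulen-4-yl acetate, via bis(triethylsilyl) ether 17 (not isolated)
Conditions: Et3SiH (3 equiv), TESOTf (0.3 equiv), CH2Cl2, −78 → −40 °C; then HF·pyridine, THF, 0 °C → rt
Reagents that add atoms: none
Why: Proposed new method: ionic hydrogenolysis with allylic transposition, in which O-silylation of the bridge ether ionises the tertiary allylic C1–O bond, the C1–C10–C9 allyl cation takes hydride from the silane at the less hindered C9 to leave the tetrasubstituted C1=C10 alkene and a C8 silyl ether of unchanged configuration, and fluoride then removes both silyl groups; the closest known reactions are silane/Lewis acid reductions of tertiary allylic ethers and ketals and hydride ring-openings of oxabicyclic alkenes.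

Step 12
Reactants: 18 (3S,3aR,4R,5R,6S)-3,6-dihydroxy-3,8-dimethyl-5-(propan-2-yl)-1,2,3,3a,4,5,6,7-octahydroazulen-4-yl acetate; 19 (2Z)-2-methylbut-2-enoic acid (angelic acid)
Product: 21 (3S,3aR,4R,5R,6S)-4-(acetyloxy)-3-hydroxy-3,8-dimethyl-5-(propan-2-yl)-1,2,3,3a,4,5,6,7-octahydroazulen-6-yl (2Z)-2-methylbut-2-enoate, via mixed anhydride 20 (not isolated)
Conditions: 19, 2,4,6-trichlorobenzoyl chloride, Et3N, toluene, rt; then 18, 80 °C (no DMAP)
Reagents that add atoms: none
Why: Yamaguchi-type mixed-anhydride esterification run without a nucleophilic catalyst, conditions that transfer the angeloyl group without Z to E isomerisation; only the secondary C8 hydroxyl reacts because the tertiary C4 hydroxyl is inert.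

**Compound list**

1 | 3-methylfuran | Cc1ccoc1 | starting material
2 | but-3-en-2-one | CC(=O)C=C | starting material
3 | 4-(3-methylfuran-2-yl)butan-2-one | CC(=O)CCc1occc1C | intermediate
4 | triethyl phosphonoacetate | CCOC(=O)CP(=O)(OCC)OCC | starting material
5 | ethyl (2E)-3-methyl-5-(3-methylfuran-2-yl)pent-2-enoate | CCOC(=O)/C=C(\C)CCc1occc1C | intermediate
6 | (2E)-3-methyl-5-(3-methylfuran-2-yl)pent-2-en-1-ol | OC/C=C(\C)CCc1occc1C | intermediate
7 | [(2S,3S)-3-methyl-3-[2-(3-methylfuran-2-yl)ethyl]oxiran-2-yl]methanol | OC[C@@H]1O[C@@]1(C)CCc1occc1C | intermediate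
8 | (2R,3S)-3-methyl-3-[2-(3-methylfuran-2-yl)ethyl]oxirane-2-carbaldehyde | O=C[C@@H]1O[C@@]1(C)CCc1occc1C | intermediate
9 | isobutylmagnesium bromide | CC(C)C[Mg]Br | starting material
10 | 3-methyl-1-[(2S,3S)-3-methyl-3-[2-(3-methylfuran-2-yl)ethyl]oxiran-2-yl]butan-1-ol (carbinol epimers) | CC(C)CC(O)[C@@H]1O[C@@]1(C)CCc1occc1C | intermediate
11 | 3-methyl-1-[(2R,3S)-3-methyl-3-[2-(3-methylfuran-2-yl)ethyl]oxiran-2-yl]butan-1-one | CC(C)CC(=O)[C@@H]1O[C@@]1(C)CCc1occc1C | intermediate
12 | triethyl({(1Z)-3-methyl-1-[(2R,3S)-3-methyl-3-[2-(3-methylfuran-2-yl)ethyl]oxiran-2-yl]but-1-en-1-yl}oxy)silane | CC(C)/C=C(/[C@@H]1O[C@@]1(C)CCc1occc1C)O[Si](CC)(CC)CC | intermediate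
13 | (1S,4S,5S,7S,8S)-4,10-dimethyl-7-(propan-2-yl)-4-[(triethylsilyl)oxy]-11-oxatricyclo[6.2.1.0(1,5)]undec-9-en-6-one (isopropyl syn to the oxygen bridge) | CC(C)[C@@H]1C(=O)[C@@H]2[C@@](C)(O[Si](CC)(CC)CC)CC[C@]23O[C@H]1C=C3C | intermediate
14 | (1S,4S,5S,7R,8S)-4,10-dimethyl-7-(propan-2-yl)-4-[(triethylsilyl)oxy]-11-oxatricyclo[6.2.1.0(1,5)]undec-9-en-6-one (isopropyl and H5 anti to the oxygen bridge) | CC(C)[C@H]1C(=O)[C@@H]2[C@@](C)(O[Si](CC)(CC)CC)CC[C@]23O[C@H]1C=C3C | intermediate
15 | lithium alkoxide of the C6 alcohol derived from 14 (C6 oxygen anti to the bridge) | CC(C)[C@H]1[C@@H]([O-])[C@@H]2[C@@](C)(O[Si](CC)(CC)CC)CC[C@]23O[C@H]1C=C3C.[Li+] | intermediate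
16 | (1S,4S,5S,6R,7R,8S)-4,10-dimethyl-7-(propan-2-yl)-4-[(triethylsilyl)oxy]-11-oxatricyclo[6.2.1.0(1,5)]undec-9-en-6-yl acetate | CC(C)[C@H]1[C@@H](OC(C)=O)[C@@H]2[C@@](C)(O[Si](CC)(CC)CC)CC[C@]23O[C@H]1C=C3C | intermediate
17 | (3S,3aR,4R,5S,6S)-3,8-dimethyl-5-(propan-2-yl)-3,6-bis[(triethylsilyl)oxy]-1,2,3,3a,4,5,6,7-octahydroazulen-4-yl acetate | CC[Si](CC)(CC)O[C@H]1CC(C)=C2CC[C@](C)(O[Si](CC)(CC)CC)[C@H]2[C@H](OC(C)=O)[C@@H]1C(C)C | intermediate
18 | (3S,3aR,4R,5R,6S)-3,6-dihydroxy-3,8-dimethyl-5-(propan-2-yl)-1,2,3,3a,4,5,6,7-octahydroazulen-4-yl acetate | O[C@H]1CC(C)=C2CC[C@](C)(O)[C@H]2[C@H](OC(C)=O)[C@@H]1C(C)C | intermediate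
19 | (2Z)-2-methylbut-2-enoic acid (angelic acid) | C/C=C(/C)C(=O)O | starting material
20 | (2Z)-2-methylbut-2-enoic 2,4,6-trichlorobenzoic anhydride | C/C=C(/C)C(=O)OC(=O)c1c(Cl)cc(Cl)cc1Cl | intermediate
21 | (3S,3aR,4R,5R,6S)-4-(acetyloxy)-3-hydroxy-3,8-dimethyl-5-(propan-2-yl)-1,2,3,3a,4,5,6,7-octahydroazulen-6-yl (2Z)-2-methylbut-2-enoate | C/C=C(/C)C(=O)O[C@H]1CC(C)=C2CC[C@](C)(O)[C@H]2[C@H](OC(C)=O)[C@@H]1C(C)C | target

**Totals**

Total step count: 12. Longest linear sequence: 12 steps (1 and 2 to 21).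

**Three steps most likely to fail, with fallbacks**

Step 9 (the (4+3) cycloaddition). The trisubstituted epoxide may ionise at the tertiary C4 instead of C5, or the cycloadduct may form with H5 syn to the oxygen bridge. The fallback sets out from 11 and generates the oxyallyl cation under basic instead of Lewis acidic conditions. Chloride opens the epoxide of 11 at the carbon next to the carbonyl (LiCl, AcOH, THF) to give (5S,6S)-5-chloro-6-hydroxy-2,6-dimethyl-8-(3-methylfuran-2-yl)octan-4-one F1. Silylation of the tertiary hydroxyl (TESOTf, 2,6-lutidine) gives the silyl ether of the chloro ketone F2. Enolisation and loss of chloride in a polar medium (Et3N, LiClO4, Et2O, or CF3CH2ONa in CF3CH2OH) then gives a free oxyallyl cation that the tethered furan traps; after the same DBU equilibration this returns to the route at 14. In this variant C5 is planar in the cation, so the facial selectivity rests on the C4 stereocenter alone.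

Step 11 (reductive opening of the oxygen bridge). The silyl triflate may ionise the C8–O bond instead, or the allyl cation may lose a proton to a diene. The fallback sets out from 16 and replaces the cationic hydride capture by an addition and reductive elimination pair. Markovnikov addition of anhydrous HBr (CH2Cl2, −78 °C) puts hydrogen on C9 and bromine on the tertiary C10, giving the tertiary bromide of the saturated tricycle F3. Zinc dust in ethanol then effects a Boord-type reductive β-elimination in which the C10–Zn bond expels the C1 oxygen; this can only form C1=C10 and frees the C8 hydroxyl, giving the mono-silyl ether of the ring-opened hydroxy acetate F4. HF·pyridine removes the silyl group and the route is rejoined at 18.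

Step 10 (facial selectivity of the C6 reduction). The C4 methyl group sits near the face the hydride must use, so the C6 epimer could dominate. The fallback sets out from 14 and lets the C8 hydroxyl direct the reduction after the bridge is opened. HBr addition to 14 gives the bromo ketone F5, and zinc-mediated β-elimination gives the ring-opened hydroxy enone F6 (C6 ketone, C1=C10 alkene, free C8–OH). Hydroxyl-directed reduction with Me4NBH(OAc)3 (MeCN, AcOH, −20 °C) delivers hydride from the face of the C8 hydroxyl and gives the 1,3-anti diol F7. Mixed anhydride 20 acylates the less hindered C8 hydroxyl to the C8 angelate F8, and Ac2O with DMAP then gives the silyl-protected target F9. HF·pyridine removes the silyl group and the route is rejoined at 21.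

**Further compounds**

F1 | step 9 | (5S,6S)-5-chloro-6-hydroxy-2,6-dimethyl-8-(3-methylfuran-2-yl)octan-4-one | CC(C)CC(=O)[C@@H](Cl)[C@@](C)(O)CCc1occc1C
F2 | step 9 | (5S,6S)-5-chloro-2,6-dimethyl-8-(3-methylfuran-2-yl)-6-[(triethylsilyl)oxy]octan-4-one | CC(C)CC(=O)[C@@H](Cl)[C@@](C)(O[Si](CC)(CC)CC)CCc1occc1C
F3 | step 11 | (1S,4S,5S,6R,7R,8S)-10-bromo-4,10-dimethyl-7-(propan-2-yl)-4-[(triethylsilyl)oxy]-11-oxatricyclo[6.2.1.0(1,5)]undecan-6-yl acetate (C10 epimers) | CC(C)[C@H]1[C@@H](OC(C)=O)[C@@H]2[C@@](C)(O[Si](CC)(CC)CC)CC[C@]23O[C@H]1CC3(C)Br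
F4 | step 11 | (3S,3aR,4R,5R,6S)-6-hydroxy-3,8-dimethyl-5-(propan-2-yl)-3-[(triethylsilyl)oxy]-1,2,3,3a,4,5,6,7-octahydroazulen-4-yl acetate | O[C@H]1CC(C)=C2CC[C@](C)(O[Si](CC)(CC)CC)[C@H]2[C@H](OC(C)=O)[C@@H]1C(C)C
F5 | step 10 | (1S,4S,5S,7R,8S)-10-bromo-4,10-dimethyl-7-(propan-2-yl)-4-[(triethylsilyl)oxy]-11-oxatricyclo[6.2.1.0(1,5)]undecan-6-one (C10 epimers) | CC(C)[C@H]1C(=O)[C@@H]2[C@@](C)(O[Si](CC)(CC)CC)CC[C@]23O[C@H]1CC3(C)Br
F6 | step 10 | (3S,3aS,5R,6S)-6-hydroxy-3,8-dimethyl-5-(propan-2-yl)-3-[(triethylsilyl)oxy]-2,3,3a,5,6,7-hexahydroazulen-4(1H)-one | O[C@H]1CC(C)=C2CC[C@](C)(O[Si](CC)(CC)CC)[C@H]2C(=O)[C@@H]1C(C)C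
F7 | step 10 | (3S,3aR,4R,5R,6S)-3,8-dimethyl-5-(propan-2-yl)-3-[(triethylsilyl)oxy]-1,2,3,3a,4,5,6,7-octahydroazulene-4,6-diol | O[C@H]1CC(C)=C2CC[C@](C)(O[Si](CC)(CC)CC)[C@H]2[C@H](O)[C@@H]1C(C)C
F8 | step 10 | (3S,3aR,4R,5S,6S)-4-hydroxy-3,8-dimethyl-5-(propan-2-yl)-3-[(triethylsilyl)oxy]-1,2,3,3a,4,5,6,7-octahydroazulen-6-yl (2Z)-2-methylbut-2-enoate | C/C=C(/C)C(=O)O[C@H]1CC(C)=C2CC[C@](C)(O[Si](CC)(CC)CC)[C@H]2[C@H](O)[C@@H]1C(C)C
F9 | step 10 | (3S,3aR,4R,5R,6S)-4-(acetyloxy)-3,8-dimethyl-5-(propan-2-yl)-3-[(triethylsilyl)oxy]-1,2,3,3a,4,5,6,7-octahydroazulen-6-yl (2Z)-2-methylbut-2-enoate | C/C=C(/C)C(=O)O[C@H]1CC(C)=C2CC[C@](C)(O[Si](CC)(CC)CC)[C@H]2[C@H](OC(C)=O)[C@@H]1C(C)C
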